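**Retrosynthetic overview**

1. The target ester is cut first at the acyl C–O bond (made last), then at C2–C3 of the C30 chain (key step).
2. Key C2–C3 bond: octacos-1-ene 1, hydroborated with 9-BBN 2, gives a nucleophilic C28 alkyl group. Ethyl bromoacetate 3 supplies C1–C2, its α-carbon acting as the electrophile (enolonium, a2 equivalent). Two carbons that are normally both nucleophilic are thus joined through borane 4 to give ethyl triacontanoate 5.
3. Acyl C–O bond: ester exchange of 5 with tyrosol 6 at the primary alcohol gives Basalethanolide B 7.
4. No ring is formed (the benzene ring arrives with 6) and there is no stereocentre to set.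

Assumption: the acyl chain of the SMILES is read as 30 carbons (triacontanoyl); the molecule is achiral, so the single-enantiomer requirement is met trivially; octacos-1-ene is taken as a catalogue α-olefin.

**Route**

Step 1
Reactants: 1 octacos-1-ene, 2 9-borabicyclo[3.3.1]nonane (9-BBN), 3 ethyl bromoacetate
Product: 5 ethyl triacontanoate, via B-octacosyl-9-BBN 4 (not isolated)
Conditions: 2 (1.05 equiv), THF, 65 °C, 3 h; then 3 (1.1 equiv), KOtBu (1.1 equiv, added slowly), t-BuOH/THF, 20 °C, 1 h; evaporate, crystallise from acetone
Reagents that add atoms: none
Why: Anti-Markovnikov hydroboration places boron on C1 of 1; the potassium enolate of 3 then adds to boron and the octacosyl group shifts from boron to the bromine-bearing α-carbon with loss of bromide (Brown α-alkylation of an α-bromo ester with a B-alkyl-9-BBN, a borate 1,2-shift in which the α-bromo ester is the enolonium equivalent), and t-BuOH protonates the boron enolate to release the ester; no stereocentre is formed.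

Step 2
Reactants: 5 ethyl triacontanoate, 6 tyrosol (4-(2-hydroxyethyl)phenol)
Product: 7 Basalethanolide B (2-(4-hydroxyphenyl)ethyl triacontanoate)
Conditions: Novozym 435 (immobilised Candida antarctica lipase B), 6 (3 equiv), toluene/2-methyl-2-butanol 1:1, 5 Å MS, 65 °C, 48 h
Reagents that add atoms: none
Why: Lipase-catalysed transesterification: the acyl-enzyme formed from 5 is captured only by the primary aliphatic alcohol of 6 (the phenol is not a substrate), the sieves remove ethanol to drive the equilibrium, and no stereocentre is involved.

**Compound list**

1 | octacos-1-ene (achiral) | C=CCCCCCCCCCCCCCCCCCCCCCCCCCC | starting material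
2 | 9-borabicyclo[3.3.1]nonane (9-BBN, drawn as the monomer) | [H]B1C2CCCC1CCC2 | starting material
3 | ethyl bromoacetate | BrCC(=O)OCC | starting material
4 | B-octacosyl-9-BBN (9-octacosyl-9-borabicyclo[3.3.1]nonane) | CCCCCCCCCCCCCCCCCCCCCCCCCCCCB1C2CCCC1CCC2 | intermediate
5 | ethyl triacontanoate | CCCCCCCCCCCCCCCCCCCCCCCCCCCCCC(=O)OCC | intermediate
6 | tyrosol (4-(2-hydroxyethyl)phenol) | OCCc1ccc(O)cc1 | starting material
7 | Basalethanolide B (2-(4-hydroxyphenyl)ethyl triacontanoate, achiral) | CCCCCCCCCCCCCCCCCCCCCCCCCCCCCC(=O)OCCc1ccc(O)cc1 | target

**Summary**

Total step count: 2.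
Longest linear sequence: 2 steps (1 → 5 → 7).

Steps most likely to fail (the route has only two steps, so both are ranked, the riskier first):

- Step 1. The waxy C28 borane 4 may dissolve poorly at 20 °C, and a ring B–C bond of the 9-BBN cage can migrate in place of the octacosyl group, lowering the yield. The fallback sets out from 1 and comes back at 5. It makes the same C2–C3 bond in open-shell fashion: ethyl iodoacetate adds to 1 by iodine atom transfer (Et3B, air, benzene, 25 °C), the electrophilic α-ester radical attacking the terminal alkene carbon. This gives ethyl 4-iodotriacontanoate F1 (racemic at C4; the centre disappears in the next operation). Bu3SnH and catalytic AIBN in toluene at 80 °C then replace iodine by hydrogen and deliver 5.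

- Step 2. The lipase may turn over a C30 acyl donor slowly, and 5 and 6 have opposite solubility demands. The fallback sets out from 5 and comes back at 7. Saponification (KOH, EtOH/THF, reflux; then HCl) gives triacontanoic acid F2. This is esterified with 6 under Brønsted acid catalysis (TsOH·H2O, toluene, Dean–Stark, reflux); the phenol does not esterify under these conditions, so only the primary alcohol reacts.

**Further compounds**

F1 | step 1 | ethyl 4-iodotriacontanoate (racemic) | CCCCCCCCCCCCCCCCCCCCCCCCCCC(I)CCC(=O)OCC
F2 | step 2 | triacontanoic acid | CCCCCCCCCCCCCCCCCCCCCCCCCCCCCC(=O)O
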